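## The problem

The target is epicatechin-(4β→6)-epigallocatechin 3,3′-di-O-gallate: an upper (2R,3R)-flavan-3-ol whose C4 (S, aryl group trans to the 3-OH) is bonded to C6 of ring A of a lower (2R,3R)-flavan-3-ol, which carries one gallate on O3 and one on a meta oxygen (O3′) of its pyrogallol ring B. The central difficulty is the C4(upper)–C6(lower) bond: a flavan-4-yl cation attacks a complete 5,7-dioxygenated flavan mainly at C8, so the natural union gives the 4→8 isomer unless C8 is blocked. The feature that removes this difficulty is that lower C6 lies para to O1 (through C8a) and between C5–O and C7–O: without its C4–C4a bond, ring A is a 3,5-dioxyphenyl ether whose two ortho carbons (the future C4a and C8) are equivalent, and without the whole C2–C3–C4 bridge it is phloroglucinol (5), in which all three ring carbons are the same. Of the five stereocentres, upper C2 and C3 come with (−)-epicatechin (1) and direct the aryl group at C4 to the face trans to O3; the lower C2/C3 pair (cis) is too remote to be induced by the upper unit and must be brought in with its absolute configuration. Ring B of the lower unit needs one meta oxygen set apart from its two neighbours, and of the thirteen hydroxyls only lower O3 and O3′ are acylated while upper O3 stays free. The interflavan bond is cleaved by protic acid, 2,3-cis flavans epimerise at C2 in base, the free polyphenol is air-sensitive, and the aryl gallate can migrate to the neighbouring 4′-OH or be lost in base; the esters must therefore come late and the last unmasking must be neutral.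

## Retrosynthesis

**Protecting groups.** Target 18 is traced to 17, in which all eleven phenols and upper O3 are masked as thirteen benzyl ethers and one diphenylmethylene acetal (O4′/O5′). No skeletal bond is cut. One neutral hydrogenolysis is asked to remove everything without touching the esters or the interflavan bond.

**Esters.** The two acyl–oxygen bonds of 17 are cut together, giving diol 15 and two molecules of acid 16. In 15 the only free hydroxyls are lower O3 and O3′, so one twofold esterification needs no selectivity. Carrying an aryl ester through the earlier organometallic and basic steps would be the worse choice. Diol 15 comes from allyl ether 14; the allyl group is what marked O3′ from the start.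

**Lower ring C (key cut).** In 14 the C4–C4a bond of the lower unit is cut, which gives aryl ether 13 with an oxirane at C3/C4. Against cutting O1–C2: closure through a benzylic cation at C2 would favour the 2,3-trans isomer. Against cutting C4(upper)–C6: that is the cut that raises the 6/8 problem. Here both ortho carbons of the ether ring are equivalent, so the forward reaction has no regiochemical choice at carbon. It is only asked to open the oxirane at its terminal carbon (6-endo) and leave C2 and C3 untouched. The precursor lacks ring C, and its two halves are held together by one ether bond only.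

**Fragment union.** Ether 13 comes from diphenol 12 by benzylation, and in 12 the O1–C2 bond is cut to give phenol 6 and epoxy alcohol 11. This divides the molecule into halves of similar size. The forward Mitsunobu etherification must invert the carbinol carbon of 11 (erythro to threo, which becomes 2,3-cis) and must choose the para hydroxyl of 6, the only one not flanked by the flavanyl group.

**Interflavan bond.** In 6 the upper C4–aryl bond is cut to give the C4 ether 4 and phloroglucinol 5. Because 5 has one kind of carbon, this arylation has no regiochemistry; it only has to enter trans to the 3-benzyloxy group (4β). Ether 4 comes from 3 by oxidation at C4, 3 from 2 and 2 from 1 by benzylation.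

**Lower C3 unit and ring B.** Epoxy alcohol 11 comes from racemic allylic alcohol 10 by kinetic resolution through asymmetric epoxidation, which fixes both lower stereocentres in one step. Alcohol 10 comes from aldehyde 9 by vinyl addition (C2–C3 bond), 9 from 8 by allylation, and 8 from 3,4,5-trihydroxybenzaldehyde 7. The acetal of 8 ties up two adjacent oxygens and leaves the single meta hydroxyl that becomes O3′.

## Roads not taken

Alternative 1: Cut C4(upper)–C6(lower) and join 4 with the complete lower flavan A1, whose C8 is blocked by bromine, by Lewis acid-promoted arylation; the bromine would fall in the final hydrogenolysis. This is the route most chemists would draw first. A1 needs a full enantioselective synthesis of a 2,3-cis flavan with differentiated ring B before the union (arene allylation, dihydroxylation, cyclisation to the 2,3-trans isomer, oxidation and reduction to cis). Its bromination must then choose C8 over C6, which is the same 6/8 problem with a smaller electrophile. The arylation finally has to take place at a carbon flanked by two benzyloxy groups, the slowest position of ring A. The chosen plan makes the interflavan bond to 5, where no choice exists, and builds the lower ring afterwards in two steps from the union.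

Alternative 2: Cut C3–C4 and O1–C2 of the lower ring C and close it by an inverse-demand hetero-Diels–Alder reaction between ortho-quinone methide A3, generated on the phloroglucinol ring after union with 5, and (Z)-enol gallate A2. On paper this gives ring C, the cis relationship and both esters at once. In an enol ester, however, the aryl-bearing carbon is the nucleophilic terminus, so bonding to the methide carbon there leads to the 3-aryl-2-acyloxy (isoflavan) connectivity; the flavan forms only if aryl stabilisation wins. The two faces of planar A3 differ only through stereocentres four or more bonds away, so the absolute configuration of lower C2/C3 would not be controlled. The chosen plan brings both centres in with 11 and breaks no bond at either in the ring closure.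

Alternative 3: Cut the same C4–C6 bond with reversed polarity: bromine–lithium exchange on the 6-bromo flavan A5, addition to the C4 carbonyl of ketone A4, and ionic deoxygenation at C4. The position of the bond is certain, but the hydride enters the C4 cation trans to the 3-benzyloxy group and leaves the aryl group cis to it, which is the 4α linkage and the wrong configuration. In addition A4 has an acidic C3–H next to the carbonyl (epimerisation to 2,3-trans), and A5 again requires a complete lower flavan. The chosen plan lets the arene attack the cation, which is the direction that gives 4β.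

Key step: step 11

Remark on the chemistry: the SMILES is read as epicatechin-(4β→6)-epigallocatechin 3,3′-di-O-gallate (upper unit 2R,3R,4S; lower unit 2R,3R); positions are given in flavan numbering, and 1, 5, 7 and 16 are taken as commercial.

## Route

Step 1
Reactants: 1 (−)-epicatechin
Product: 2 5,7,3′,4′-tetra-O-benzyl-(−)-epicatechin
Conditions: BnBr (4.4 equiv), K2CO3, DMF, 0 °C → rt
Reagents that add atoms: benzyl bromide, BrCc1ccccc1
Why: Williamson etherification; carbonate deprotonates the four phenols but not the C3 alcohol, and the mild base should avoid epimerisation at C2.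

Step 2
Reactants: 2 5,7,3′,4′-tetra-O-benzyl-(−)-epicatechin
Product: 3 3,5,7,3′,4′-penta-O-benzyl-(−)-epicatechin
Conditions: NaH, BnBr, DMF, 0 °C → rt
Reagents that add atoms: benzyl bromide, BrCc1ccccc1
Why: Williamson etherification of the secondary alkoxide; the ether keeps upper O3 out of the Mitsunobu and esterification steps and is removed with the others at the end.

Step 3
Reactants: 3 3,5,7,3′,4′-penta-O-benzyl-(−)-epicatechin
Product: 4 4β-(2-hydroxyethoxy)-3,5,7,3′,4′-penta-O-benzylepicatechin
Conditions: DDQ (2 equiv), HOCH2CH2OH (excess), CH2Cl2, rt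
Reagents that add atoms: ethylene glycol, OCCO
Why: DDQ benzylic oxidation; hydride is taken from C4, the position activated by O5, O7 and O1 of ring A, and the cation is trapped by the glycol on the face trans to the 3-benzyloxy group.

Step 4
Reactants: 4 4β-(2-hydroxyethoxy)-3,5,7,3′,4′-penta-O-benzylepicatechin; 5 phloroglucinol
Product: 6 4β-(2,4,6-trihydroxyphenyl)-3,5,7,3′,4′-penta-O-benzylepicatechin
Conditions: 5 (5 equiv), BF3·OEt2, THF–CH2Cl2, −40 → 0 °C
Reagents that add atoms: none
Why: Friedel–Crafts arylation of the C4 cation, the reaction behind acid-catalysed capture of procyanidin units by phloroglucinol; 5 has one kind of ring carbon, so there is no regiochemistry, and attack trans to the axial 3-benzyloxy group should set C4 as 4β. The excess of 5 suppresses a second arylation.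

Step 5
Reactants: 7 3,4,5-trihydroxybenzaldehyde
Product: 8 7-hydroxy-2,2-diphenyl-1,3-benzodioxole-5-carbaldehyde
Conditions: Ph2CCl2, Ph2O, 175 °C
Reagents that add atoms: dichlorodiphenylmethane, ClC(Cl)(c1ccccc1)c1ccccc1
Why: Acetalisation of a catechol pair; both adjacent pairs of 7 are equivalent, so a single acetal forms and exactly one meta hydroxyl (the future O3′) stays free.

Step 6
Reactants: 8 7-hydroxy-2,2-diphenyl-1,3-benzodioxole-5-carbaldehyde
Product: 9 7-(allyloxy)-2,2-diphenyl-1,3-benzodioxole-5-carbaldehyde
Conditions: allyl bromide, K2CO3, DMF, rt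
Reagents that add atoms: allyl bromide, C=CCBr
Why: Williamson etherification; the allyl ether is orthogonal to benzyl ethers and the acetal and is removed in step 12.

Step 7
Reactants: 9 7-(allyloxy)-2,2-diphenyl-1,3-benzodioxole-5-carbaldehyde
Product: 10 rac-1-[7-(allyloxy)-2,2-diphenyl-1,3-benzodioxol-5-yl]prop-2-en-1-ol
Conditions: CH2=CHMgBr, THF, −78 → 0 °C; aq. NH4Cl
Reagents that add atoms: vinylmagnesium bromide, C=C[Mg]Br
Why: Grignard addition to the aldehyde; forms the future C2–C3 bond of the lower unit as a racemic secondary allylic alcohol.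

Step 8
Reactants: 10 rac-1-[7-(allyloxy)-2,2-diphenyl-1,3-benzodioxol-5-yl]prop-2-en-1-ol
Product: 11 (S)-[7-(allyloxy)-2,2-diphenyl-1,3-benzodioxol-5-yl][(2R)-oxiran-2-yl]methanol (erythro)
Conditions: Ti(OiPr)4 (20 mol %), L-(+)-DIPT (25 mol %), t-BuOOH (0.45 equiv), 4 Å MS, CH2Cl2, −20 °C
Reagents that add atoms: tert-butyl hydroperoxide, CC(C)(C)OO
Why: Sharpless kinetic resolution; with L-(+)-tartrate the (R)-enantiomer of 10 should be epoxidised fast, on the face that gives the erythro epoxy alcohol, so the carbinol centre is set by selection and the oxirane centre by the reagent, while the slow (S)-enantiomer of 10 stays behind. The allyl ether is not an allylic alcohol and should not react.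

Step 9
Reactants: 6 4β-(2,4,6-trihydroxyphenyl)-3,5,7,3′,4′-penta-O-benzylepicatechin; 11 (S)-[7-(allyloxy)-2,2-diphenyl-1,3-benzodioxol-5-yl][(2R)-oxiran-2-yl]methanol
Product: 12 4β-{2,6-dihydroxy-4-[(R)-[7-(allyloxy)-2,2-diphenyl-1,3-benzodioxol-5-yl][(2R)-oxiran-2-yl]methoxy]phenyl}-3,5,7,3′,4′-penta-O-benzylepicatechin
Conditions: PPh3, DIAD, THF, 0 °C → rt
Reagents that add atoms: none
Why: Mitsunobu etherification; SN2 displacement at the oxyphosphonium of 11 inverts the carbinol carbon (S to R, erythro to threo), which is the relationship that becomes 2,3-cis. The para hydroxyl of 6 is the only phenol not flanked by the flavanyl group and should react first; the adjacent oxirane disfavours ionisation at the benzylic carbon. Any diastereomer from the minor enantiomer of 11 should be separable here, since 6 is a single enantiomer.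

Step 10
Reactants: 12 (diphenol from step 9)
Product: 13 4β-{2,6-bis(benzyloxy)-4-[(R)-[7-(allyloxy)-2,2-diphenyl-1,3-benzodioxol-5-yl][(2R)-oxiran-2-yl]methoxy]phenyl}-3,5,7,3′,4′-penta-O-benzylepicatechin
Conditions: BnBr, Cs2CO3, Bu4NI (cat.), DMF, rt → 40 °C
Reagents that add atoms: benzyl bromide, BrCc1ccccc1
Why: Williamson etherification of the two hindered phenols (the future O5 and O7); oxirane, acetal and allyl ether are stable to carbonate, and the phenoxides cannot reach the oxirane intramolecularly.

Step 11
Reactants: 13 (oxirane ether from step 10)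
Product: 14 3,5,7,3′,4′-penta-O-benzylepicatechin-(4β→6)-[3′-O-allyl-5,7-di-O-benzyl-4′,5′-O-(diphenylmethylene)epigallocatechin]
Conditions: AuCl3 (5 mol %), AgOTf (15 mol %), 2,6-di-tert-butyl-4-methylpyridine (10 mol %), ClCH2CH2Cl, 0 °C → rt
Reagents that add atoms: none
Why: Friedel–Crafts epoxide–arene cyclialkylation: the cationic gold Lewis acid binds the oxirane oxygen, the ring carbon ortho to the ether oxygen (ortho/para to three oxygens) opens the oxirane at its primary carbon with anti displacement, and loss of a proton from the arenium ion and protonation of the alkoxide give the 3-OH. The closest known reaction type is the gold trichloride/silver triflate-catalysed cyclialkylation of electron-rich aryl glycidyl ethers to chroman-3-ols. Ring C of the lower unit closes in the 6-endo mode (C4–C4a bond, both oxirane carbons in the new ring); the 5-exo mode (attack at C3, giving a 3-hydroxymethyl-2,3-dihydrobenzofuran) is disfavoured because the two-atom O–C2 tether cannot place the ortho carbon behind the C3–O bond and C3 is the more hindered, inductively deactivated carbon. No new stereocentre is formed: C2 is untouched and the C3–O bond is not broken, so the (2R,3R) threo ether becomes the 2,3-cis flavan-3-ol. The step needs endo over exo opening, secured as stated, and oxirane activation without ionisation of the benzylic C2–O aryl ether, secured by the oxirane being the better Lewis base and a σ-acceptor next to C2. It needs no choice between a 6- and an 8-linkage, because the two ortho carbons of the 4-alkoxy-2,6-bis(benzyloxy)phenyl ring are exchanged by rotation about the aryl–C4 bond and either closure gives 14. The hindered pyridine should keep traces of triflic acid from the interflavan bond and the acetal.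

Step 12
Reactants: 14 (allyl ether from step 11)
Product: 15 3,5,7,3′,4′-penta-O-benzylepicatechin-(4β→6)-[5,7-di-O-benzyl-4′,5′-O-(diphenylmethylene)epigallocatechin]
Conditions: Pd(PPh3)4 (5 mol %), morpholine, THF, rt
Reagents that add atoms: none
Why: Tsuji–Trost deallylation; zerovalent palladium ionises the aryl allyl ether to a π-allyl complex that morpholine captures, freeing O3′ while benzyl ethers, acetal and the secondary alcohol are untouched.

Step 13
Reactants: 15 (diol from step 12); 16 3,4,5-tris(benzyloxy)benzoic acid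
Product: 17 3,5,7,3′,4′-penta-O-benzylepicatechin-(4β→6)-{5,7-di-O-benzyl-4′,5′-O-(diphenylmethylene)-3,3′-bis-O-[3,4,5-tris(benzyloxy)benzoyl]epigallocatechin}
Conditions: 16 (3 equiv), DCC, DMAP, CH2Cl2, 0 °C → rt
Reagents that add atoms: none
Why: Steglich esterification; the phenolic O3′ and the axial O3 of the lower unit are the only free hydroxyls, so both gallates go on in one step. Lower O3 is remote from the upper unit in a 4→6 dimer and should be as accessible as in a monomeric flavan.

Step 14
Reactants: 17 (bis-gallate from step 13)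
Product: 18 epicatechin-(4β→6)-epigallocatechin 3,3′-di-O-gallate (CNP0237700.1)
Conditions: H2 (1 atm), Pd(OH)2/C, THF–MeOH–H2O, rt
Reagents that add atoms: none
Why: Hydrogenolysis cleaves the thirteen benzyl ethers and the diphenylmethylene acetal under neutral conditions, which the esters, the interflavan bond and both C2–O1 bonds should survive. A neutral medium and short contact time should keep the 3′-gallate from migrating to O4′.

## Compound list

1 | (−)-epicatechin | Oc1ccc(cc1O)[C@H]1Oc2cc(O)cc(O)c2C[C@H]1O | starting material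
2 | 5,7,3′,4′-tetra-O-benzyl-(−)-epicatechin | c1ccccc1COc1ccc(cc1OCc1ccccc1)[C@H]1Oc2cc(OCc3ccccc3)cc(OCc3ccccc3)c2C[C@H]1O | intermediate
3 | 3,5,7,3′,4′-penta-O-benzyl-(−)-epicatechin | c1ccccc1COc1ccc(cc1OCc1ccccc1)[C@H]1Oc2cc(OCc3ccccc3)cc(OCc3ccccc3)c2C[C@H]1OCc1ccccc1 | intermediate
4 | 4β-(2-hydroxyethoxy)-3,5,7,3′,4′-penta-O-benzylepicatechin | OCCO[C@H]1c2c(OCc3ccccc3)cc(OCc3ccccc3)cc2O[C@H](c2ccc(OCc3ccccc3)c(OCc3ccccc3)c2)[C@@H]1OCc1ccccc1 | intermediate
5 | phloroglucinol | Oc1cc(O)cc(O)c1 | starting material
6 | 4β-(2,4,6-trihydroxyphenyl)-3,5,7,3′,4′-penta-O-benzylepicatechin | Oc1cc(O)c(c(O)c1)[C@H]1c2c(OCc3ccccc3)cc(OCc3ccccc3)cc2O[C@H](c2ccc(OCc3ccccc3)c(OCc3ccccc3)c2)[C@@H]1OCc1ccccc1 | intermediate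
7 | 3,4,5-trihydroxybenzaldehyde | O=Cc1cc(O)c(O)c(O)c1 | starting material
8 | 7-hydroxy-2,2-diphenyl-1,3-benzodioxole-5-carbaldehyde | O=Cc1cc(O)c2OC(c3ccccc3)(c3ccccc3)Oc2c1 | intermediate
9 | 7-(allyloxy)-2,2-diphenyl-1,3-benzodioxole-5-carbaldehyde | O=Cc1cc(OCC=C)c2OC(c3ccccc3)(c3ccccc3)Oc2c1 | intermediate
10 | rac-1-[7-(allyloxy)-2,2-diphenyl-1,3-benzodioxol-5-yl]prop-2-en-1-ol (racemate) | C=CC(O)c1cc(OCC=C)c2OC(c3ccccc3)(c3ccccc3)Oc2c1 | intermediate
11 | (S)-[7-(allyloxy)-2,2-diphenyl-1,3-benzodioxol-5-yl][(2R)-oxiran-2-yl]methanol | O[C@@H](c1cc(OCC=C)c2OC(c3ccccc3)(c3ccccc3)Oc2c1)[C@H]1CO1 | intermediate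
12 | 4β-{2,6-dihydroxy-4-[(R)-[7-(allyloxy)-2,2-diphenyl-1,3-benzodioxol-5-yl][(2R)-oxiran-2-yl]methoxy]phenyl}-3,5,7,3′,4′-penta-O-benzylepicatechin | Oc1cc(O[C@H](c2cc(OCC=C)c3OC(c4ccccc4)(c4ccccc4)Oc3c2)[C@H]2CO2)cc(O)c1[C@H]1c2c(OCc3ccccc3)cc(OCc3ccccc3)cc2O[C@H](c2ccc(OCc3ccccc3)c(OCc3ccccc3)c2)[C@@H]1OCc1ccccc1 | intermediate
13 | 4β-{2,6-bis(benzyloxy)-4-[(R)-[7-(allyloxy)-2,2-diphenyl-1,3-benzodioxol-5-yl][(2R)-oxiran-2-yl]methoxy]phenyl}-3,5,7,3′,4′-penta-O-benzylepicatechin | c1ccccc1COc1cc(O[C@H](c2cc(OCC=C)c3OC(c4ccccc4)(c4ccccc4)Oc3c2)[C@H]2CO2)cc(OCc2ccccc2)c1[C@H]1c2c(OCc3ccccc3)cc(OCc3ccccc3)cc2O[C@H](c2ccc(OCc3ccccc3)c(OCc3ccccc3)c2)[C@@H]1OCc1ccccc1 | intermediate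
14 | 3,5,7,3′,4′-penta-O-benzylepicatechin-(4β→6)-[3′-O-allyl-5,7-di-O-benzyl-4′,5′-O-(diphenylmethylene)epigallocatechin] | C=CCOc1cc([C@H]2Oc3cc(OCc4ccccc4)c([C@H]4c5c(OCc6ccccc6)cc(OCc6ccccc6)cc5O[C@H](c5ccc(OCc6ccccc6)c(OCc6ccccc6)c5)[C@@H]4OCc4ccccc4)c(OCc4ccccc4)c3C[C@H]2O)cc2OC(c3ccccc3)(c3ccccc3)Oc12 | intermediate
15 | 3,5,7,3′,4′-penta-O-benzylepicatechin-(4β→6)-[5,7-di-O-benzyl-4′,5′-O-(diphenylmethylene)epigallocatechin] | Oc1cc([C@H]2Oc3cc(OCc4ccccc4)c([C@H]4c5c(OCc6ccccc6)cc(OCc6ccccc6)cc5O[C@H](c5ccc(OCc6ccccc6)c(OCc6ccccc6)c5)[C@@H]4OCc4ccccc4)c(OCc4ccccc4)c3C[C@H]2O)cc2OC(c3ccccc3)(c3ccccc3)Oc12 | intermediate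
16 | 3,4,5-tris(benzyloxy)benzoic acid | O=C(O)c1cc(OCc2ccccc2)c(OCc2ccccc2)c(OCc2ccccc2)c1 | starting material
17 | 3,5,7,3′,4′-penta-O-benzylepicatechin-(4β→6)-{5,7-di-O-benzyl-4′,5′-O-(diphenylmethylene)-3,3′-bis-O-[3,4,5-tris(benzyloxy)benzoyl]epigallocatechin} | O=C(Oc1cc([C@H]2Oc3cc(OCc4ccccc4)c([C@H]4c5c(OCc6ccccc6)cc(OCc6ccccc6)cc5O[C@H](c5ccc(OCc6ccccc6)c(OCc6ccccc6)c5)[C@@H]4OCc4ccccc4)c(OCc4ccccc4)c3C[C@H]2OC(=O)c2cc(OCc3ccccc3)c(OCc3ccccc3)c(OCc3ccccc3)c2)cc2OC(c3ccccc3)(c3ccccc3)Oc12)c1cc(OCc2ccccc2)c(OCc2ccccc2)c(OCc2ccccc2)c1 | intermediate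
18 | epicatechin-(4β→6)-epigallocatechin 3,3′-di-O-gallate (CNP0237700.1) | O=C(Oc1cc([C@H]2Oc3cc(O)c([C@H]4c5c(O)cc(O)cc5O[C@H](c5ccc(O)c(O)c5)[C@@H]4O)c(O)c3C[C@H]2OC(=O)c2cc(O)c(O)c(O)c2)cc(O)c1O)c1cc(O)c(O)c(O)c1 | target

## Step count and risk

Total: 14 steps. Longest linear sequence: 10 steps (1 → 18 through steps 1–4 and 9–14; the branch from 7 through steps 5–8 and 9–14 is equally long).

**Step 11 (key step).** What may go wrong is opening of the activated oxirane at its internal carbon (exo mode), or ionisation of the benzylic C2–O aryl ether before the ring closes, with loss of the C2 configuration or of the whole lower half. The fallback changes the nucleophile from a neutral arene under Lewis acid to a metal phenoxide. It sets out from 12: two equivalents of EtMgBr in toluene give the bis(bromomagnesium) phenoxide, whose carbon ortho to the phenoxide oxygen should be alkylated by the magnesium-bound oxirane at its terminal carbon, giving the chroman-3-ol diphenol F1. Benzylation of the two phenols of F1 (BnBr, K2CO3, DMF) returns to the route at 14.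

**Step 9.** What may go wrong is etherification at an ortho hydroxyl or at two hydroxyls, and partial ionisation of the activated benzylic alcohol so that inversion is incomplete. The fallback removes the choice between hydroxyls before the union. It sets out from 6: TBDPSCl and imidazole should silylate only the unhindered para hydroxyl to give silyl ether F2; BnBr and Cs2CO3 give the bis-benzyl ether F3; Bu4NF frees the para-phenol F4. Mitsunobu reaction of F4, which has a single hydroxyl, with 11 at low temperature returns to the route at 13.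

**Step 8.** What may go wrong is too small a rate difference between the enantiomers of an aryl vinyl carbinol, or Lewis acid-induced ionisation of the electron-rich carbinol, so that 11 is formed with insufficient enantiomeric purity. The fallback separates resolution from epoxidation. It sets out from 10: acylation with vinyl acetate and Candida antarctica lipase B should convert the (R)-enantiomer into the (R)-acetate F5; methanolysis (K2CO3, MeOH) gives the (R)-allylic alcohol F6; epoxidation of F6 with Ti(OiPr)4, L-(+)-DIPT and t-BuOOH is the matched case, runs to full conversion and returns to the route at 11.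

**Step 4.** What may go wrong is a second arylation of the adduct, which still has two nucleophilic ring carbons, and acid-promoted reversal of the arylation. The fallback changes the mode of activation from an oxophilic acid to a thiophilic silver salt. It sets out from 4: exchange with benzyl mercaptan (BF3·OEt2, CH2Cl2, −40 °C) gives the 4β-benzylsulfanyl ether F7; AgBF4 in THF in the presence of excess 5 ionises only the C–S bond, so the sulfur-free product cannot be ionised again, and the route is rejoined at 6.

## Further compounds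

F1 | step 11 | 3,5,7,3′,4′-penta-O-benzylepicatechin-(4β→6)-[3′-O-allyl-4′,5′-O-(diphenylmethylene)epigallocatechin] (lower 5,7-diphenol) | C=CCOc1cc([C@H]2Oc3cc(O)c([C@H]4c5c(OCc6ccccc6)cc(OCc6ccccc6)cc5O[C@H](c5ccc(OCc6ccccc6)c(OCc6ccccc6)c5)[C@@H]4OCc4ccccc4)c(O)c3C[C@H]2O)cc2OC(c3ccccc3)(c3ccccc3)Oc12
F2 | step 9 | 4β-[4-(tert-butyldiphenylsilyloxy)-2,6-dihydroxyphenyl]-3,5,7,3′,4′-penta-O-benzylepicatechin | CC(C)(C)[Si](c1ccccc1)(c1ccccc1)Oc1cc(O)c(c(O)c1)[C@H]1c2c(OCc3ccccc3)cc(OCc3ccccc3)cc2O[C@H](c2ccc(OCc3ccccc3)c(OCc3ccccc3)c2)[C@@H]1OCc1ccccc1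
F3 | step 9 | 4β-[2,6-bis(benzyloxy)-4-(tert-butyldiphenylsilyloxy)phenyl]-3,5,7,3′,4′-penta-O-benzylepicatechin | CC(C)(C)[Si](c1ccccc1)(c1ccccc1)Oc1cc(OCc2ccccc2)c(c(OCc2ccccc2)c1)[C@H]1c2c(OCc3ccccc3)cc(OCc3ccccc3)cc2O[C@H](c2ccc(OCc3ccccc3)c(OCc3ccccc3)c2)[C@@H]1OCc1ccccc1
F4 | step 9 | 4β-[2,6-bis(benzyloxy)-4-hydroxyphenyl]-3,5,7,3′,4′-penta-O-benzylepicatechin | Oc1cc(OCc2ccccc2)c(c(OCc2ccccc2)c1)[C@H]1c2c(OCc3ccccc3)cc(OCc3ccccc3)cc2O[C@H](c2ccc(OCc3ccccc3)c(OCc3ccccc3)c2)[C@@H]1OCc1ccccc1
F5 | step 8 | (R)-1-[7-(allyloxy)-2,2-diphenyl-1,3-benzodioxol-5-yl]prop-2-en-1-yl acetate | CC(=O)O[C@H](C=C)c1cc(OCC=C)c2OC(c3ccccc3)(c3ccccc3)Oc2c1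
F6 | step 8 | (R)-1-[7-(allyloxy)-2,2-diphenyl-1,3-benzodioxol-5-yl]prop-2-en-1-ol | O[C@H](C=C)c1cc(OCC=C)c2OC(c3ccccc3)(c3ccccc3)Oc2c1
F7 | step 4 | 4β-(benzylsulfanyl)-3,5,7,3′,4′-penta-O-benzylepicatechin | c1ccccc1CS[C@H]1c2c(OCc3ccccc3)cc(OCc3ccccc3)cc2O[C@H](c2ccc(OCc3ccccc3)c(OCc3ccccc3)c2)[C@@H]1OCc1ccccc1
A1 | alternative 1 | 8-bromo-3′-O-allyl-5,7-di-O-benzyl-4′,5′-O-(diphenylmethylene)epigallocatechin | C=CCOc1cc([C@H]2Oc3c(Br)c(OCc4ccccc4)cc(OCc4ccccc4)c3C[C@H]2O)cc2OC(c3ccccc3)(c3ccccc3)Oc12
A2 | alternative 2 | (Z)-2-{2,2-diphenyl-7-[3,4,5-tris(benzyloxy)benzoyloxy]-1,3-benzodioxol-5-yl}ethenyl 3,4,5-tris(benzyloxy)benzoate | O=C(O/C=C\c1cc(OC(=O)c2cc(OCc3ccccc3)c(OCc3ccccc3)c(OCc3ccccc3)c2)c2OC(c3ccccc3)(c3ccccc3)Oc2c1)c1cc(OCc2ccccc2)c(OCc2ccccc2)c(OCc2ccccc2)c1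
A3 | alternative 2 | 3,5-bis(benzyloxy)-6-methylidene-4-(3,5,7,3′,4′-penta-O-benzylepicatechin-4β-yl)cyclohexa-2,4-dien-1-one | C=C1C(=O)C=C(OCc2ccccc2)C(=C1OCc1ccccc1)[C@H]1c2c(OCc3ccccc3)cc(OCc3ccccc3)cc2O[C@H](c2ccc(OCc3ccccc3)c(OCc3ccccc3)c2)[C@@H]1OCc1ccccc1
A4 | alternative 3 | 3,5,7,3′,4′-penta-O-benzyl-4-oxoepicatechin (2,3-cis flavanonol) | O=C1c2c(OCc3ccccc3)cc(OCc3ccccc3)cc2O[C@H](c2ccc(OCc3ccccc3)c(OCc3ccccc3)c2)[C@@H]1OCc1ccccc1
A5 | alternative 3 | 6-bromo-3′-O-allyl-5,7-di-O-benzyl-3-O-(tert-butyldimethylsilyl)-4′,5′-O-(diphenylmethylene)epigallocatechin | C=CCOc1cc([C@H]2Oc3cc(OCc4ccccc4)c(Br)c(OCc4ccccc4)c3C[C@H]2O[Si](C)(C)C(C)(C)C)cc2OC(c3ccccc3)(c3ccccc3)Oc12
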